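Plan
1. The target is a 3-hydroxyphenyl ketone on C6 of a 5,7-dihydroxy-2,2-dimethyl-2H-chromene with a prenyl group on C8; it has no stereocentre and no stereogenic double bond, so no stereochemistry has to be set.
2. Retrosynthesis: after two ester groups are removed (O5 acetate, ring-B pivalate), the pyran bond C4–C4a and the C8–prenyl bond are cut in one retro-step, giving a ring-A bis-ether with 1,1-dimethylpropargyl on O1 and 1,1-dimethylallyl on O7.
3. Enabling feature: the chain O1–C2(Me)2–C3=C4–C4a of the pyran ring is the retron of an aryl 1,1-dimethylpropargyl ether, and the C8 prenyl group ortho to the C7 oxygen is the retron of an aryl 1,1-dimethylallyl ether; both ethers sit on phloroglucinol ring A, whose two free carbons (C4a, C8) flank O1.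
4. Further cuts: the two ether C–O bonds (O1, para to the ketone, is the most acidic; the ortho oxygens are told apart by chelation) and the aryl–carbonyl bond (Houben–Hoesch acylation of phloroglucinol with O-pivaloyl 3-hydroxybenzonitrile).
5. Forward order: ring B is protected, ring A is acylated, O1 and then O7 are etherified, O5 is acetylated, one heating operation sets the prenyl group and closes the pyran ring, and both esters are removed last.

Key step: step 7

Remark: ring-A atoms of all intermediates are cited by the chromene numbering of the target (O1, C2, C3, C4, C4a, C5, C6, C7, C8, C8a). The allyl carbonate of step 5 is made in step 4 and is not assumed to be purchasable.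

Step 1
Reactants: 1 3-hydroxybenzonitrile
Product: 2 3-cyanophenyl pivalate
Conditions: PivCl, Et3N, DMAP (cat.), CH2Cl2, 0 °C → rt
Reagents that add atoms: pivaloyl chloride, CC(C)(C)C(Cl)=O
Why: DMAP-catalysed O-acylation of a phenol by an acid chloride; the hindered pivalate is chosen because it should withstand the acidic acylation of step 2, the bases of steps 3 to 6 and heat, and leaves by mild methanolysis at the end.

Step 2
Reactants: 2 3-cyanophenyl pivalate; 3 phloroglucinol
Product: 5 3-(2,4,6-trihydroxybenzoyl)phenyl pivalate, via ketiminium chloride 4 (not isolated)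
Conditions: ZnCl2, HCl (g), Et2O, 0 °C; then H2O, 100 °C
Reagents that add atoms: water, O
Why: Houben–Hoesch reaction, in which the nitrile activated by HCl and ZnCl2 acylates the electron-rich, threefold symmetric phloroglucinol once (the ketiminium salt 4 deactivates the ring against a second acylation) and hot water hydrolyses 4 to the ketone while the hindered aryl pivalate should persist.

Step 3
Reactants: 5 3-(2,4,6-trihydroxybenzoyl)phenyl pivalate; 6 3-chloro-3-methylbut-1-yne
Product: 7 3-[2,6-dihydroxy-4-(2-methylbut-3-yn-2-yloxy)benzoyl]phenyl pivalate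
Conditions: DBU, CuCl2·2H2O (cat.), MeCN, 0 °C
Reagents that add atoms: none
Why: Copper-catalysed propargylic etherification (substitution through a copper acetylide) at the most acidic and only unhindered ring-A hydroxyl, the one para to the ketone (future O1), the two ortho hydroxyls being hydrogen-bonded to or shielded by the aroyl group, so that one equivalent of 6 at 0 °C should limit over-alkylation.

Step 4
Reactants: 8 2-methylbut-3-en-2-ol
Product: 9 isobutyl 2-methylbut-3-en-2-yl carbonate
Conditions: n-BuLi, THF, 0 °C; then i-BuOCOCl, 0 °C → rt
Reagents that add atoms: isobutyl chloroformate, CC(C)COC(Cl)=O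
Why: O-acylation of a lithium alkoxide by a chloroformate, the standard route to a tertiary allylic carbonate.

Step 5
Reactants: 7 3-[2,6-dihydroxy-4-(2-methylbut-3-yn-2-yloxy)benzoyl]phenyl pivalate; 9 isobutyl 2-methylbut-3-en-2-yl carbonate
Product: 10 3-[2-hydroxy-6-(2-methylbut-3-en-2-yloxy)-4-(2-methylbut-3-yn-2-yloxy)benzoyl]phenyl pivalate
Conditions: Pd(PPh3)4 (cat.), THF, 0 °C
Reagents that add atoms: none
Why: Tsuji–Trost O-allylation, in which zerovalent palladium ionises 9 with loss of CO2 to a 1,1-dimethyl-π-allyl complex and isobutoxide, the phenoxide of one of the two equivalent ortho hydroxyls attacks the more substituted allyl terminus under kinetic control at 0 °C to give the tertiary ether on O7, and the remaining hydroxyl (O5), now firmly chelated to the ketone, resists a second allylation.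

Step 6
Reactants: 10 3-[2-hydroxy-6-(2-methylbut-3-en-2-yloxy)-4-(2-methylbut-3-yn-2-yloxy)benzoyl]phenyl pivalate
Product: 11 3-[2-acetoxy-6-(2-methylbut-3-en-2-yloxy)-4-(2-methylbut-3-yn-2-yloxy)benzoyl]phenyl pivalate
Conditions: Ac2O, DMAP (cat.), pyridine, rt
Reagents that add atoms: acetic anhydride, CC(=O)OC(C)=O
Why: DMAP-catalysed acetylation of the remaining chelated phenol, which installs a temporary block on O5 so that O5 cannot compete with O1 in the ring closure of step 7 and which is removed together with the pivalate in step 8.

Step 7
Reactants: 11 3-[2-acetoxy-6-(2-methylbut-3-en-2-yloxy)-4-(2-methylbut-3-yn-2-yloxy)benzoyl]phenyl pivalate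
Product: 15 3-[5-acetoxy-7-hydroxy-2,2-dimethyl-8-(3-methylbut-2-enyl)-2H-chromene-6-carbonyl]phenyl pivalate, via C-prenyl propargyl ether 12 (not isolated), via allenylphenol 13 (not isolated), via ortho-quinone methide 14 (not isolated)
Conditions: o-xylene (degassed, dilute), 100 °C; then 140 °C
Reagents that add atoms: none
Why: At 100 °C only the 1,1-dimethylallyl ether should react: its aromatic Claisen [3,3] shift can end productively only at C8 (the other ortho carbon, C6, carries the aroyl group) and enolisation gives 12 with the prenyl group in place; at 140 °C the 1,1-dimethylpropargyl ether of 12 undergoes its own [3,3] shift to the one free ring carbon, C4a, which makes the C4–C4a bond, and enolisation (13), a [1,5]-hydrogen shift from the O1 hydroxyl to the central allene carbon (14) and a thermal disrotatory oxa-6π electrocyclisation give 15. The closest known reaction types are the thermal ortho-Claisen rearrangement of aryl 1,1-dimethylallyl ethers to ortho-prenylphenols and the thermal cyclisation of aryl 1,1-dimethylpropargyl ethers to 2,2-dimethyl-2H-chromenes, run here in one flask. The pyran ring of 15 differs from the open ether chain of 11 by a single new ring bond, C4–C4a, formed through a six-membered chair-like pericyclic transition state, the O1–C2 bond being given up in that shift and restored by the 6π closure of the oxatriene O1=C8a–C4a=C4–C3=C2. No stereocentre arises, since C2 carries two methyl groups and the cis geometry of C3=C4 is fixed by the ring. The step needs three kinds of regiocontrol: the allyl shift must precede the propargyl shift, which the lower barrier of the allyl ether and the two-stage heating should secure; the propargyl group must go to C4a, which is the only unsubstituted carbon once C8 is prenylated (shifts to substituted carbons give dienones that cannot enolise and revert); and the ring must close through O1 and not O5, which the O5 acetate secures by leaving O1–H as the only hydroxyl beside the allene.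

Step 8
Reactants: 15 3-[5-acetoxy-7-hydroxy-2,2-dimethyl-8-(3-methylbut-2-enyl)-2H-chromene-6-carbonyl]phenyl pivalate
Product: 16 [5,7-dihydroxy-2,2-dimethyl-8-(3-methylbut-2-enyl)-2H-chromen-6-yl](3-hydroxyphenyl)methanone
Conditions: K2CO3, MeOH, rt, argon; then aq. NH4Cl
Reagents that add atoms: none
Why: Base-promoted methanolysis (transesterification) of the two aryl esters, under which the chromene, the prenyl group and the diaryl ketone should be inert, the phenoxides being kept under argon to avoid oxidation.

Compound list
1 | 3-hydroxybenzonitrile | N#Cc1cccc(O)c1 | starting material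
2 | 3-cyanophenyl pivalate | CC(C)(C)C(=O)Oc1cccc(C#N)c1 | intermediate
3 | phloroglucinol (benzene-1,3,5-triol) | Oc1cc(O)cc(O)c1 | starting material
4 | [(3-pivaloyloxyphenyl)(2,4,6-trihydroxyphenyl)methylidene]ammonium chloride (ketiminium chloride, not isolated) | [Cl-].[NH2+]=C(c1cccc(OC(=O)C(C)(C)C)c1)c1c(O)cc(O)cc1O | intermediate
5 | 3-(2,4,6-trihydroxybenzoyl)phenyl pivalate | CC(C)(C)C(=O)Oc1cccc(C(=O)c2c(O)cc(O)cc2O)c1 | intermediate
6 | 3-chloro-3-methylbut-1-yne | C#CC(C)(C)Cl | starting material
7 | 3-[2,6-dihydroxy-4-(2-methylbut-3-yn-2-yloxy)benzoyl]phenyl pivalate | CC(C)(C)C(=O)Oc1cccc(C(=O)c2c(O)cc(OC(C)(C)C#C)cc2O)c1 | intermediate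
8 | 2-methylbut-3-en-2-ol | C=CC(C)(C)O | starting material
9 | isobutyl 2-methylbut-3-en-2-yl carbonate | C=CC(C)(C)OC(=O)OCC(C)C | intermediate
10 | 3-[2-hydroxy-6-(2-methylbut-3-en-2-yloxy)-4-(2-methylbut-3-yn-2-yloxy)benzoyl]phenyl pivalate | CC(C)(C)C(=O)Oc1cccc(C(=O)c2c(O)cc(OC(C)(C)C#C)cc2OC(C)(C)C=C)c1 | intermediate
11 | 3-[2-acetoxy-6-(2-methylbut-3-en-2-yloxy)-4-(2-methylbut-3-yn-2-yloxy)benzoyl]phenyl pivalate | CC(C)(C)C(=O)Oc1cccc(C(=O)c2c(OC(C)=O)cc(OC(C)(C)C#C)cc2OC(C)(C)C=C)c1 | intermediate
12 | 3-[6-acetoxy-2-hydroxy-3-(3-methylbut-2-enyl)-4-(2-methylbut-3-yn-2-yloxy)benzoyl]phenyl pivalate (C-prenyl propargyl ether, not isolated) | CC(C)(C)C(=O)Oc1cccc(C(=O)c2c(OC(C)=O)cc(OC(C)(C)C#C)c(CC=C(C)C)c2O)c1 | intermediate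
13 | 3-[2-acetoxy-4,6-dihydroxy-3-(3-methylbuta-1,2-dienyl)-5-(3-methylbut-2-enyl)benzoyl]phenyl pivalate (allenylphenol, not isolated) | CC(C)(C)C(=O)Oc1cccc(C(=O)c2c(OC(C)=O)c(C=C=C(C)C)c(O)c(CC=C(C)C)c2O)c1 | intermediate
14 | 3-[2-acetoxy-6-hydroxy-5-(3-methylbut-2-enyl)-3-(3-methylbut-2-enylidene)-4-oxocyclohexa-1,5-diene-1-carbonyl]phenyl pivalate (ortho-quinone methide, not isolated) | CC(C)=CC=C1C(=O)C(CC=C(C)C)=C(O)C(C(=O)c2cccc(OC(=O)C(C)(C)C)c2)=C1OC(C)=O | intermediate
15 | 3-[5-acetoxy-7-hydroxy-2,2-dimethyl-8-(3-methylbut-2-enyl)-2H-chromene-6-carbonyl]phenyl pivalate | CC(C)=CCc1c(O)c(C(=O)c2cccc(OC(=O)C(C)(C)C)c2)c(OC(C)=O)c2c1OC(C)(C)C=C2 | intermediate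
16 | [5,7-dihydroxy-2,2-dimethyl-8-(3-methylbut-2-enyl)-2H-chromen-6-yl](3-hydroxyphenyl)methanone | CC(C)=CCc1c(O)c(C(=O)c2cccc(O)c2)c(O)c2c1OC(C)(C)C=C2 | target

Total step count: 8
Longest linear sequence: 7 steps (steps 1, 2, 3, 5, 6, 7, 8); step 4 is a side branch.

Steps most likely to fail

Step 7. What may go wrong: the two sigmatropic shifts may not be cleanly resolved in time, so that the propargyl group migrates to C8 before the allyl group has left O7. The allyl group is then forced through a Claisen–Cope relay that delivers a reverse-prenyl group at C4a. Prolonged heating may also cost the O5 acetate and reopen closure through O5. Fallback: it sets out from 11 and comes back at 15, and separates the two events with a ring closure that involves no sigmatropic shift. Compound 11 is warmed in toluene at 90 °C only until the allyl ether is consumed and the C-prenyl propargyl ether 12 is isolated. Compound 12 is then treated with Ph3PAuNTf2 (cat., monovalent gold) in CH2Cl2 at rt. This 6-endo-dig hydroarylation of the aryl propargyl ether, a known route to 2H-chromenes, should form C4–C4a directly at the only free ring carbon without breaking O1–C2 and without involving any phenol oxygen, to give 15. No compound outside the compound list is made (entry F0).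

Step 5. What may go wrong: ionisation of the tertiary propargylic aryl ether or binding of the terminal alkyne by the zerovalent palladium catalyst, drift from the branched ether to the linear O-prenyl ether by re-ionisation, and double allylation. Fallback: it sets out from 7 and comes back at 12, and brings in the prenyl group directly at carbon without any O-allyl ether. Compound 7 is C-alkylated with 1-bromo-3-methylbut-2-ene and DBU in THF at rt; the two free ring carbons are equivalent, so one C-prenyl product should form: 3-[2,6-dihydroxy-3-(3-methylbut-2-enyl)-4-(2-methylbut-3-yn-2-yloxy)benzoyl]phenyl pivalate F1. One equivalent of Ac2O in pyridine at 0 °C should then acetylate the less hindered hydroxyl (the one next to the free ring C–H, future O5) to give 12. Compound 12 is heated at 140 °C as in the second stage of step 7.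

Step 2. What may go wrong: loss of the pivalate protecting group during the hot acidic hydrolysis of the ketiminium salt, or sluggish activation of the ester-bearing nitrile. Fallback: it sets out from 1 and 3 and comes back at 7, and moves the ring-B protection behind the acylation. The Houben–Hoesch reaction of unprotected 1 with 3 (ZnCl2, HCl, Et2O; then hot water) gives, through [(3-hydroxyphenyl)(2,4,6-trihydroxyphenyl)methylidene]ammonium chloride F2, the tetraol (3-hydroxyphenyl)(2,4,6-trihydroxyphenyl)methanone F3. Copper-catalysed etherification with 6 and one equivalent of DBU should take place at the most acidic hydroxyl, para to the ketone, to give [2,6-dihydroxy-4-(2-methylbut-3-yn-2-yloxy)phenyl](3-hydroxyphenyl)methanone F4. One equivalent of pivaloyl chloride in pyridine at 0 °C should then acylate the only unhindered, non-chelated phenol (ring B) to give 7.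

Further compounds
F0 | step 7 | none | none
F1 | step 5 | 3-[2,6-dihydroxy-3-(3-methylbut-2-enyl)-4-(2-methylbut-3-yn-2-yloxy)benzoyl]phenyl pivalate | CC(C)(C)C(=O)Oc1cccc(C(=O)c2c(O)cc(OC(C)(C)C#C)c(CC=C(C)C)c2O)c1
F2 | step 2 | [(3-hydroxyphenyl)(2,4,6-trihydroxyphenyl)methylidene]ammonium chloride | [Cl-].[NH2+]=C(c1cccc(O)c1)c1c(O)cc(O)cc1O
F3 | step 2 | (3-hydroxyphenyl)(2,4,6-trihydroxyphenyl)methanone | O=C(c1cccc(O)c1)c1c(O)cc(O)cc1O
F4 | step 2 | [2,6-dihydroxy-4-(2-methylbut-3-yn-2-yloxy)phenyl](3-hydroxyphenyl)methanone | C#CC(C)(C)Oc1cc(O)c(C(=O)c2cccc(O)c2)c(O)c1
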